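**Plan**
Retrosynthesis (ring numbering: O1; C2 bears 4-hydroxyphenyl; C3 bears the aroyl group; C4 bears 4-hydroxybenzyl; C5 bears 2,4-dihydroxyphenyl). After the phenol protecting groups, one retro-step cuts the ketone C(=O)–C3 bond together with the ring bond O1–C2, leaving an aroyl chloride and an acyclic (E)-styrene. The styrene is then cut at C2=C3 (olefination) and at C4–C5 (aldol).
Forward: auxiliary acylation, anti-aldol (C4–C5), silylation, reduction and oxidation, olefination (C2=C3). The tetrahydrofuran, the only non-aromatic ring, then closes in the same event that brings in the aroyl group, and two deprotections finish the route.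
Enabling feature: C2 carries both the ring oxygen O1 and a para-oxygenated phenyl ring and lies β to the ketone carbonyl, so C(=O)–C3–C2(aryl)–O1 is the retron of a styrene oxy-acylation. The para oxygen stabilises first a radical and then a cation at C2, and the oxygen on C5 stands ready to trap that cation.
Stereochemistry: C4 and C5 come from (4S)-4-benzyl-1,3-oxazolidin-2-one (derived from L-phenylalanine) in the anti-aldol. C3 follows from C4, and C2 from C3, within the key step. The target is the all-trans (2S,3S,4S,5S) isomer, which is also the least strained one.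

Key step: step 10

Remark: the benzyl-protected building blocks 1, 5 and 11 are taken as commercially available. The ring numbering above is also used for the acyclic precursors.

Step 1
Reactants: 1 3-[4-(benzyloxy)phenyl]propanoic acid; 2 (4S)-4-benzyl-1,3-oxazolidin-2-one
Product: 4 (4S)-4-benzyl-3-{3-[4-(benzyloxy)phenyl]propanoyl}-1,3-oxazolidin-2-one, via mixed pivalic anhydride 3 (not isolated)
Conditions: PivCl, Et3N, THF, −20 °C; then LiCl, 2, −20 °C to rt
Reagents that add atoms: pivaloyl chloride, CC(C)(C)C(=O)Cl (its acyl group stands only in intermediate 3)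
Why: Mixed-anhydride N-acylation of an oxazolidinone, in which the hindered pivaloyl carbonyl of 3 directs the LiCl-activated auxiliary to the propanoyl carbonyl and no stereocentre is touched.

Step 2
Reactants: 4 N-acyl oxazolidinone; 5 2,4-bis(benzyloxy)benzaldehyde
Product: 7 (4S)-4-benzyl-3-{(2R,3S)-2-[4-(benzyloxy)benzyl]-3-[2,4-bis(benzyloxy)phenyl]-3-hydroxypropanoyl}-1,3-oxazolidin-2-one (anti aldol), via trimethylsilyl ether 6 (not isolated)
Conditions: MgCl2 (20 mol %), Et3N, Me3SiCl, EtOAc, 23 °C; then AcOH, THF/H2O, rt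
Reagents that add atoms: chlorotrimethylsilane, C[Si](C)(C)Cl (its silyl group stands only in intermediate 6)
Why: Evans magnesium halide-catalysed anti-aldol reaction, in which soft enolisation gives the chelated Z-magnesium enolate, the face opposite the auxiliary benzyl group attacks the non-enolisable aromatic aldehyde through a boat-like transition state, and silylation makes the addition irreversible, so that C4 and C5 are set in the anti relation.

Step 3
Reactants: 7 anti aldol
Product: 8 triethylsilyl ether of 7, (4S)-4-benzyl-3-{(2R,3S)-2-[4-(benzyloxy)benzyl]-3-[2,4-bis(benzyloxy)phenyl]-3-(triethylsilyloxy)propanoyl}-1,3-oxazolidin-2-one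
Conditions: Et3SiOTf, 2,6-lutidine, CH2Cl2, −78 to 0 °C
Reagents that add atoms: triethylsilyl trifluoromethanesulfonate, CC[Si](CC)(CC)OS(=O)(=O)C(F)(F)F
Why: Silylation of a hindered secondary alcohol by a silyl triflate and a non-nucleophilic base, cold enough to avoid retro-aldol cleavage; the triethylsilyl group is chosen because it protects now and must leave from oxygen in step 10.

Step 4
Reactants: 8 silylated aldol imide
Product: 9 (2S,3S)-2-[4-(benzyloxy)benzyl]-3-[2,4-bis(benzyloxy)phenyl]-3-(triethylsilyloxy)propan-1-ol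
Conditions: LiBH4, H2O (1 equiv), Et2O/THF, 0 °C
Reagents that add atoms: none
Why: Reductive cleavage of an N-acyl oxazolidinone by LiBH4, which attacks the exocyclic imide carbonyl and leaves the silyl ether, the benzyl ethers and both stereocentres untouched.

Step 5
Reactants: 9 primary alcohol
Product: 10 (2R,3S)-2-[4-(benzyloxy)benzyl]-3-[2,4-bis(benzyloxy)phenyl]-3-(triethylsilyloxy)propanal
Conditions: Dess–Martin periodinane, NaHCO3, CH2Cl2, 0 °C to rt
Reagents that add atoms: none
Why: Dess–Martin oxidation under buffered, non-basic conditions should stop at the aldehyde without epimerising C4 or eliminating the β-silyloxy group.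

Step 6
Reactants: 11 1-(benzyloxy)-4-(chloromethyl)benzene
Product: 12 diethyl [4-(benzyloxy)benzyl]phosphonate
Conditions: P(OEt)3 (neat), 140 °C
Reagents that add atoms: triethyl phosphite, CCOP(OCC)OCC
Why: Michaelis–Arbuzov reaction of a reactive benzylic chloride with triethyl phosphite.

Step 7
Reactants: 10 aldehyde; 12 benzylphosphonate
Product: 14 {[(1S,2S,3E)-2-[4-(benzyloxy)benzyl]-1-[2,4-bis(benzyloxy)phenyl]-4-[4-(benzyloxy)phenyl]but-3-en-1-yl]oxy}triethylsilane, via potassium phosphonate carbanion 13 (not isolated)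
Conditions: 12, KN(SiMe3)2, THF, −78 °C; then 10, −78 °C to rt
Reagents that add atoms: KN(SiMe3)2, C[Si](C)(C)[N-][Si](C)(C)C.[K+] (its potassium stands only in intermediate 13)
Why: Horner–Wadsworth–Emmons olefination with a semi-stabilised benzylphosphonate anion should give the (E)-styrene through reversible addition and elimination from the more stable trans-oxaphosphetane, and adding 10 to the preformed anion at −78 °C limits enolisation at C4.

Step 8
Reactants: 15 2,4-dihydroxybenzoic acid
Product: 16 tert-butyldimethylsilyl 2,4-bis(tert-butyldimethylsilyloxy)benzoate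
Conditions: TBSCl (3.3 equiv), imidazole, DMF, rt to 40 °C
Reagents that add atoms: tert-butylchlorodimethylsilane, CC(C)(C)[Si](C)(C)Cl
Why: Exhaustive imidazole-promoted silylation of both phenols and the carboxylic acid.

Step 9
Reactants: 16 tris-silyl compound
Product: 17 2,4-bis(tert-butyldimethylsilyloxy)benzoyl chloride
Conditions: (COCl)2, DMF (cat.), CH2Cl2, 0 °C to rt; used crude
Reagents that add atoms: oxalyl chloride, O=C(Cl)C(=O)Cl
Why: Direct conversion of a silyl ester into the acid chloride by the chloroiminium salt from oxalyl chloride and DMF, which proceeds without free HCl so that the two aryl silyl ethers survive.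

Step 10
Reactants: 14 (E)-styrene silyl ether; 17 aroyl chloride
Product: 21 [2,4-bis(tert-butyldimethylsilyloxy)phenyl]{(2S,3S,4S,5S)-4-[4-(benzyloxy)benzyl]-5-[2,4-bis(benzyloxy)phenyl]-2-[4-(benzyloxy)phenyl]oxolan-3-yl}methanone (all-trans), via aroyl radical 18 (not isolated), via benzylic radical 19 (not isolated), via benzylic cation 20 (not isolated)
Conditions: fac-Ir(ppy)3 (2 mol %), 17 (2 equiv), 2,6-di-tert-butylpyridine (0.2 equiv), MeCN/CH2Cl2 (1:1), blue LED (450 nm), 25 °C, Ar
Reagents that add atoms: none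
Why: Proposed new method: photoexcited fac-Ir(ppy)3 should transfer one electron to 17, which loses chloride to give the nucleophilic σ-aroyl radical 18; 18 adds to the styrene carbon remote from the aryl ring (future C3, the new C(=O)–C3 bond) to give the para-alkoxybenzylic radical 19, and the tetravalent iridium left by the first event oxidises 19 to the quinone-methide-like cation 20, so that the cycle is redox-neutral. The oxygen of the C5 triethylsilyl ether then captures C2 and chloride removes the silyl group as Et3SiCl, which closes the tetrahydrofuran at O1–C2; counted from the original alkene the closure is 5-endo-trig, but it is in fact the collapse of a free benzylic cation onto a nearby oxygen, so that the usual stereoelectronic penalty does not apply. The closest known reaction types are the photoredox three-component oxy-acylation of styrenes (aroyl radical, styrene, alcohol) and radical-polar crossover carboetherification; new are the internal, allylically branched styrene, the ring closure in this mode and the silyl ether as internal nucleophile. C3 is set in the radical addition: in the rotamer that holds C4–H in the alkene plane (least A(1,3) strain) the branched C5 carbinol arm covers one face and the slimmer benzyl CH2 the other, so that 18 should enter anti to C5 and end trans to the C4 benzyl group. C2 is set in the ring closure: the planar cation closes through the envelope in which its aryl group turns away from the adjacent C3 aroyl group, which gives the 2,3-trans and hence 2,5-trans relation of the all-trans, least strained isomer. The step needs regioselective addition at C3 (secured by benzylic stabilisation at C2), capture of 20 by the C5 oxygen rather than by the ortho-silyloxy oxygen of the new aroyl ring (flavanone-type six-ring) or loss of H-3 to a chalcone (secured by the more nucleophilic alkyl silyl ether, the faster five-ring closure and the near absence of base), and an aroyl radical without a weak C–H bond in 1,5-reach (secured by silyl and not benzyl ethers on this ring).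

Step 11
Reactants: 21 protected ketone
Product: 22 (2,4-dihydroxyphenyl){(2S,3S,4S,5S)-4-[4-(benzyloxy)benzyl]-5-[2,4-bis(benzyloxy)phenyl]-2-[4-(benzyloxy)phenyl]oxolan-3-yl}methanone
Conditions: Bu4NF/AcOH (1:1, 2.5 equiv), THF, 0 °C
Reagents that add atoms: none
Why: Fluoride cleavage of aryl silyl ethers, buffered by acetic acid so that enolate formation (epimerisation at C3, retro-oxa-Michael opening of O1–C2) and reclosure by the freed ortho-phenol cannot start.

Step 12
Reactants: 22 tetrabenzyl ether
Product: 23 (2,4-dihydroxyphenyl)[(2S,3S,4S,5S)-5-(2,4-dihydroxyphenyl)-4-(4-hydroxybenzyl)-2-(4-hydroxyphenyl)oxolan-3-yl]methanone (target)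
Conditions: H2 (1 atm), Pd/C (10 %), EtOAc/MeOH, rt, stopped at full conversion
Reagents that add atoms: none
Why: Catalytic hydrogenolysis, in which aryl benzyl ethers (phenol leaving groups, unhindered CH2) should cleave well before the hindered secondary ring C–O bonds, while the ketone is deactivated as a hydrogen-bonded 2,4-dihydroxyphenyl ketone and no stereocentre is touched.

**Compound list**
1 | 3-[4-(benzyloxy)phenyl]propanoic acid | OC(=O)CCc1ccc(OCc2ccccc2)cc1 | starting material
2 | (4S)-4-benzyl-1,3-oxazolidin-2-one | O=C1OC[C@H](Cc2ccccc2)N1 | starting material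
3 | 3-[4-(benzyloxy)phenyl]propanoic pivalic anhydride | CC(C)(C)C(=O)OC(=O)CCc1ccc(OCc2ccccc2)cc1 | intermediate
4 | (4S)-4-benzyl-3-{3-[4-(benzyloxy)phenyl]propanoyl}-1,3-oxazolidin-2-one | O=C1OC[C@H](Cc2ccccc2)N1C(=O)CCc1ccc(OCc2ccccc2)cc1 | intermediate
5 | 2,4-bis(benzyloxy)benzaldehyde | O=Cc1ccc(OCc2ccccc2)cc1OCc1ccccc1 | starting material
6 | trimethylsilyl ether of anti aldol 7 | O=C1OC[C@H](Cc2ccccc2)N1C(=O)[C@H](Cc1ccc(OCc2ccccc2)cc1)[C@@H](c1ccc(OCc2ccccc2)cc1OCc1ccccc1)O[Si](C)(C)C | intermediate
7 | anti aldol, (2R,3S) in the acyl chain, (4S) in the auxiliary | O=C1OC[C@H](Cc2ccccc2)N1C(=O)[C@H](Cc1ccc(OCc2ccccc2)cc1)[C@@H](c1ccc(OCc2ccccc2)cc1OCc1ccccc1)O | intermediate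
8 | triethylsilyl ether of 7 | O=C1OC[C@H](Cc2ccccc2)N1C(=O)[C@H](Cc1ccc(OCc2ccccc2)cc1)[C@@H](c1ccc(OCc2ccccc2)cc1OCc1ccccc1)O[Si](CC)(CC)CC | intermediate
9 | (2S,3S)-2-[4-(benzyloxy)benzyl]-3-[2,4-bis(benzyloxy)phenyl]-3-(triethylsilyloxy)propan-1-ol | OC[C@H](Cc1ccc(OCc2ccccc2)cc1)[C@@H](c1ccc(OCc2ccccc2)cc1OCc1ccccc1)O[Si](CC)(CC)CC | intermediate
10 | (2R,3S)-2-[4-(benzyloxy)benzyl]-3-[2,4-bis(benzyloxy)phenyl]-3-(triethylsilyloxy)propanal | O=C[C@H](Cc1ccc(OCc2ccccc2)cc1)[C@@H](c1ccc(OCc2ccccc2)cc1OCc1ccccc1)O[Si](CC)(CC)CC | intermediate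
11 | 1-(benzyloxy)-4-(chloromethyl)benzene | ClCc1ccc(OCc2ccccc2)cc1 | starting material
12 | diethyl [4-(benzyloxy)benzyl]phosphonate | CCOP(=O)(Cc1ccc(OCc2ccccc2)cc1)OCC | intermediate
13 | potassium salt of the benzylic carbanion of 12 | CCOP(=O)([CH-]c1ccc(OCc2ccccc2)cc1)OCC.[K+] | intermediate
14 | {[(1S,2S,3E)-2-[4-(benzyloxy)benzyl]-1-[2,4-bis(benzyloxy)phenyl]-4-[4-(benzyloxy)phenyl]but-3-en-1-yl]oxy}triethylsilane | c1cc(OCc2ccccc2)ccc1/C=C/[C@H](Cc1ccc(OCc2ccccc2)cc1)[C@@H](c1ccc(OCc2ccccc2)cc1OCc1ccccc1)O[Si](CC)(CC)CC | intermediate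
15 | 2,4-dihydroxybenzoic acid | OC(=O)c1ccc(O)cc1O | starting material
16 | tert-butyldimethylsilyl 2,4-bis(tert-butyldimethylsilyloxy)benzoate | CC(C)(C)[Si](C)(C)OC(=O)c1ccc(O[Si](C)(C)C(C)(C)C)cc1O[Si](C)(C)C(C)(C)C | intermediate
17 | 2,4-bis(tert-butyldimethylsilyloxy)benzoyl chloride | ClC(=O)c1ccc(O[Si](C)(C)C(C)(C)C)cc1O[Si](C)(C)C(C)(C)C | intermediate
18 | 2,4-bis(tert-butyldimethylsilyloxy)benzoyl radical | O=[C]c1ccc(O[Si](C)(C)C(C)(C)C)cc1O[Si](C)(C)C(C)(C)C | intermediate
19 | C2 benzylic radical after aroyl addition at C3 (C3, C4, C5 as in 21) | O=C(c1ccc(O[Si](C)(C)C(C)(C)C)cc1O[Si](C)(C)C(C)(C)C)[C@H]([CH]c1ccc(OCc2ccccc2)cc1)[C@H](Cc1ccc(OCc2ccccc2)cc1)[C@@H](c1ccc(OCc2ccccc2)cc1OCc1ccccc1)O[Si](CC)(CC)CC | intermediate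
20 | C2 benzylic cation (chloride ion pair) from oxidation of 19 | O=C(c1ccc(O[Si](C)(C)C(C)(C)C)cc1O[Si](C)(C)C(C)(C)C)[C@H]([CH+]c1ccc(OCc2ccccc2)cc1)[C@H](Cc1ccc(OCc2ccccc2)cc1)[C@@H](c1ccc(OCc2ccccc2)cc1OCc1ccccc1)O[Si](CC)(CC)CC.[Cl-] | intermediate
21 | [2,4-bis(tert-butyldimethylsilyloxy)phenyl]{(2S,3S,4S,5S)-4-[4-(benzyloxy)benzyl]-5-[2,4-bis(benzyloxy)phenyl]-2-[4-(benzyloxy)phenyl]oxolan-3-yl}methanone | O=C(c1ccc(O[Si](C)(C)C(C)(C)C)cc1O[Si](C)(C)C(C)(C)C)[C@H]1[C@H](Cc2ccc(OCc3ccccc3)cc2)[C@@H](c2ccc(OCc3ccccc3)cc2OCc2ccccc2)O[C@@H]1c1ccc(OCc2ccccc2)cc1 | intermediate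
22 | (2,4-dihydroxyphenyl){(2S,3S,4S,5S)-4-[4-(benzyloxy)benzyl]-5-[2,4-bis(benzyloxy)phenyl]-2-[4-(benzyloxy)phenyl]oxolan-3-yl}methanone | O=C(c1ccc(O)cc1O)[C@H]1[C@H](Cc2ccc(OCc3ccccc3)cc2)[C@@H](c2ccc(OCc3ccccc3)cc2OCc2ccccc2)O[C@@H]1c1ccc(OCc2ccccc2)cc1 | intermediate
23 | (2,4-dihydroxyphenyl)[(2S,3S,4S,5S)-5-(2,4-dihydroxyphenyl)-4-(4-hydroxybenzyl)-2-(4-hydroxyphenyl)oxolan-3-yl]methanone | O=C(c1ccc(O)cc1O)[C@H]1[C@H](Cc2ccc(O)cc2)[C@@H](c2ccc(O)cc2O)O[C@@H]1c1ccc(O)cc1 | target

Total step count: 12. Longest linear sequence: 9 (steps 1, 2, 3, 4, 5, 7, 10, 11, 12).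

**Steps most likely to fail**

Step 10. The hindered aroyl radical may add too slowly to the internal, branched styrene and be lost by reduction or dimerisation. The facial selectivity at C3 may be poor, or the cation may lose a proton instead of closing the ring. The fallback uses known chemistry, sets out from 14 and builds the ring first.
- The silyl ether is cleaved (Bu4NF, THF, 0 °C) to the free (1S,2S,3E)-homoallylic alcohol F1.
- 5-endo-trig iodoetherification (I2, NaHCO3, MeCN, 0 °C) proceeds by anti addition across the (E)-alkene through the least crowded transition state and should give the all-trans (2R,3S,4R,5S)-3-iodotetrahydrofuran F2.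
- Nickel-catalysed reductive cross-electrophile acylation of F2 by 17 (NiCl2(dme), 4,4'-di-tert-butyl-2,2'-bipyridine, Mn powder, DMA, rt) then forms the same C(=O)–C3 bond. The ring-bound C3 radical is met by acyl-nickel on the face opposite to both flanking substituents.
- The route is rejoined at 21.

Step 7. The basic phosphonate anion may enolise the α-branched, β-silyloxy aldehyde, which would cause epimerisation at C4 or β-elimination of the silyloxy group. The fallback sets out from 10 and avoids carbanion bases.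
- Takai olefination (CrCl2, CHI3, THF, 0 °C) should give the (1S,2S,3E)-vinyl iodide F3.
- Suzuki–Miyaura coupling of F3 with 4-(benzyloxy)phenylboronic acid (Pd(PPh3)4, K3PO4, THF/H2O, 50 °C) keeps the alkene geometry.
- The route is rejoined at 14.

Step 12. Hydrogenolysis of the two benzylic ring C–O bonds or reduction of the ketone may compete with cleavage of the last benzyl ethers. The fallback sets out from 21 and replaces hydrogen gas over Pd/C by a silane exchange.
- Pd(OAc)2, Et3SiH and Et3N in CH2Cl2 at rt should turn the four aryl benzyl ethers into aryl triethylsilyl ethers and give the hexasilyl ether F4.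
- A single buffered global desilylation (Bu4NF/AcOH, THF, 0 °C) then sets all six phenols free.
- The route is rejoined at 23.

**Further compounds**
F1 | step 10 | (1S,2S,3E)-2-[4-(benzyloxy)benzyl]-1-[2,4-bis(benzyloxy)phenyl]-4-[4-(benzyloxy)phenyl]but-3-en-1-ol | c1cc(OCc2ccccc2)ccc1/C=C/[C@H](Cc1ccc(OCc2ccccc2)cc1)[C@@H](c1ccc(OCc2ccccc2)cc1OCc1ccccc1)O
F2 | step 10 | (2R,3S,4R,5S)-4-[4-(benzyloxy)benzyl]-5-[2,4-bis(benzyloxy)phenyl]-2-[4-(benzyloxy)phenyl]-3-iodooxolane (all-trans) | I[C@H]1[C@H](Cc2ccc(OCc3ccccc3)cc2)[C@@H](c2ccc(OCc3ccccc3)cc2OCc2ccccc2)O[C@@H]1c1ccc(OCc2ccccc2)cc1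
F3 | step 7 | {[(1S,2S,3E)-2-[4-(benzyloxy)benzyl]-1-[2,4-bis(benzyloxy)phenyl]-4-iodobut-3-en-1-yl]oxy}triethylsilane | I/C=C/[C@H](Cc1ccc(OCc2ccccc2)cc1)[C@@H](c1ccc(OCc2ccccc2)cc1OCc1ccccc1)O[Si](CC)(CC)CC
F4 | step 12 | [2,4-bis(tert-butyldimethylsilyloxy)phenyl]{(2S,3S,4S,5S)-5-[2,4-bis(triethylsilyloxy)phenyl]-4-[4-(triethylsilyloxy)benzyl]-2-[4-(triethylsilyloxy)phenyl]oxolan-3-yl}methanone | O=C(c1ccc(O[Si](C)(C)C(C)(C)C)cc1O[Si](C)(C)C(C)(C)C)[C@H]1[C@H](Cc2ccc(O[Si](CC)(CC)CC)cc2)[C@@H](c2ccc(O[Si](CC)(CC)CC)cc2O[Si](CC)(CC)CC)O[C@@H]1c1ccc(O[Si](CC)(CC)CC)cc1
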